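## Structural features

The target is a furofuran lignan, a 2,6-diaryl-3,7-dioxabicyclo[3.3.0]octane. Lignan locants are used throughout: C7, C8, C9 for the half that carries the 4-hydroxy-3,5-dimethoxyphenyl (syringyl) ring, and C7', C8', C9' for the half that carries the 3,4,5-trimethoxyphenyl ring. Ring A is the tetrahydrofuran O7–C7–C8–C8'–C9' and ring B is the tetrahydrofuran O9–C9–C8–C8'–C7'; the two rings are cis-fused through the shared bond C8–C8'. The four stereocentres C7, C8, C8', C7' stand in one unbroken row, and the SMILES string decodes to 7R,8S,8'S,7'R (1R,6aS,3aS,4R in furo[3,4-c]furan numbering). H8 and H8' are cis and both aryl groups are exo (convex face, trans to the neighbouring ring carbon), which is the mirror image of the common dextrorotatory series. The bicyclic core is C2-symmetric, but the aryl groups differ by one O-methyl group, so any plan that dimerises a single C6–C3 unit loses the difference. The fragile groups are the benzylic C–O bonds at C7 and C7', which ionise in acid (epimerisation to endo-aryl isomers, Friedel–Crafts closure to aryltetralins) and are cut by hydrogenolysis, and the free 2,6-dimethoxyphenol, which is easily oxidised to a quinone methide. The real difficulty is to set four contiguous centres in one absolute sense on an unsymmetrical, acid-labile bicycle, not to make any single bond. The key step exploits three features: C8–C8' belongs to ring A and ring B at once, C7' is a benzylic carbon that can carry first a radical and then a leaving group, and O9 sits on C9 next to C8, so the protected target is a constitutional isomer of an open-chain C8–C9 epoxide whose O7 bears a cinnamyl group.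

## Logic of the disconnections

**12 ⇒ 11.** The phenolic O–H is exchanged for an O–Si bond. The free phenol would quench the organomagnesium reagent, be alkylated in the ether synthesis and bind titanium. The gain is only chemoselectivity. The demand is a group that leaves without acid, hydrogen or oxidant, since C7–O7 and C7'–O9 tolerate none of these.

**11 ⇒ 8 (key).** The bonds C8–C8' and C7'–O9 are cut, which opens ring A and ring B together and removes the stereocentres C8, C8' and C7'. In one sentence: a titanocene(III)-induced epoxide-opening radical cyclisation with iodine-triggered etherification turns the open-chain epoxy cinnamyl ether 8 into the bicycle 11. The gain is from a bicycle with four centres to an acyclic isomer in which only C7 matters, because the oxirane centre C8 is erased on the way. The demand is that one centre (C7) controls three new ones and that the benzylic C7' radical ends in a C–O bond rather than a C–H bond.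

**8 ⇒ 5 + 7.** The bond O7–C9' is cut. This is the only bond between the two halves, so the two different aryl groups enter in separate pieces and the symmetry problem disappears. The demand is O-alkylation of an alkoxide that sits next to an oxirane, without migration of the oxirane and without touching C7.

**7 ⇒ 6.** The bond C9'–Br goes back to C9'–OH. This is a simple activation. The demand is retention of the E-alkene and of the primary (conjugated) position of the leaving group.

**5 ⇒ 4.** The two C–O bonds of the oxirane (C8–O and C9–O) are cut. One operation both installs O9 and selects one enantiomer at C7. The gain is a racemic precursor. The demand is a large rate difference between the enantiomers of 4 and a mild medium for an electron-rich benzylic alcohol.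

**4 ⇒ 2 + 3.** The bond C7–C8 is cut between a carbonyl carbon and a vinyl anion. This leads to an aryl aldehyde and a C2 reagent. The only demand is 1,2-addition.

**2 ⇒ 1.** The O–Si bond is cut, which gives the commercial phenolic aldehyde.

## Other disconnections considered

**Alternative 1:** This is the first idea that comes to mind. C8–C8', C7–O and C7'–O are all cut at once. Forward, a one-electron oxidant dimerises sinapyl alcohol A1 through its C8 radicals, the bis-quinone methide closes both rings to racemic syringaresinol A2, and one phenol is then methylated. The free-radical coupling has no element that controls absolute configuration, so A2 would be racemic and a resolution would be needed. The 8–O–4' and 8–5' coupling modes compete with 8–8'. The two phenols of A2 are related by the C2 axis, so monomethylation can only be statistical. A crossed coupling is closed because the trimethoxy partner has no phenol to oxidise. The chosen plan brings in the aryl groups separately and sets the absolute sense catalytically.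

**Alternative 2:** A bond that the target lacks, C7–C7', is added in the retrosynthetic direction. This gives the all-trans cyclobutane diol A3, itself the reduced product of a crossed head-to-head [2+2] photocycloaddition of two cinnamate units. Forward, a two-electron oxidation of the phenol would trigger heterolysis of the strained C7–C7' bond to a quinone methide at C7 and a trimethoxybenzylic cation at C7', and the two hydroxymethyl groups would capture these to close both rings. The idea erases C7 and C7' elegantly. However, C8 and C8' would then depend on a tether- or auxiliary-controlled photoreaction of two almost identical alkenes, whose facial sense cannot be derived from a simple model. The oxidation also has to prefer C–C cleavage over loss of H7 and over spirodienone formation by O9. That makes two uncertain steps against one, for no saving in step count.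

**Alternative 3:** C8'–C9' and C7'–O9 are cut, so that C9' becomes a one-carbon stitch. Forward, a Lewis acid opens the cyclic methylene acetal A4 to the oxocarbenium ion O7=C9'H2, the styrene attacks through C8' (5-exo), and O9 captures the C7' cation. Here the C9 branch sits at the allylic position of the cyclising chain, where five-ring transition states prefer the 3,4-trans product, the opposite of what cis-fusion needs. The acetal can also open towards O9 and then lead to the 2,4-diaryl isomer. In addition, a methylene acetal ionises less readily than the benzylic ethers of the product. The chosen radical closure has the branch on the attacking carbon (cis preference), has no regiochemical twin, and runs without acid.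

Key step: step 6

Remark on the chemistry: with L-(+)-tartrate the fast-reacting enantiomer of a secondary allylic alcohol is the one that gives the erythro epoxy alcohol on the normally attacked face. For 4 this is the R enantiomer, because aryl outranks vinyl in the CIP order.

## Steps

Step 1
Reactants: 1 syringaldehyde (4-hydroxy-3,5-dimethoxybenzaldehyde)
Product: 2 4-[(tert-butyldimethylsilyl)oxy]-3,5-dimethoxybenzaldehyde
Conditions: TBSCl, imidazole, DMF, rt
Reagents that add atoms: tert-butyldimethylsilyl chloride, CC(C)(C)[Si](C)(C)Cl
Why: Silyl ether formation on the only acidic OH masks the phenol against the Grignard reagent, NaH and titanium. A silyl group is chosen because it leaves with fluoride and not with acid or hydrogen, which the benzylic ethers of the final bicycle would not survive.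

Step 2
Reactants: 2 4-[(tert-butyldimethylsilyl)oxy]-3,5-dimethoxybenzaldehyde; 3 vinylmagnesium bromide
Product: 4 rac-1-{4-[(tert-butyldimethylsilyl)oxy]-3,5-dimethoxyphenyl}prop-2-en-1-ol
Conditions: THF, −78 to 0 °C; then H2O
Reagents that add atoms: vinylmagnesium bromide 3, C=C[Mg]Br
Why: Grignard 1,2-addition to an aryl aldehyde forms C7–C8 and should give the racemic allylic alcohol. The aryl silyl ether is inert to the reagent at low temperature.

Step 3
Reactants: 4 rac-1-{4-[(tert-butyldimethylsilyl)oxy]-3,5-dimethoxyphenyl}prop-2-en-1-ol
Product: 5 (S)-{4-[(tert-butyldimethylsilyl)oxy]-3,5-dimethoxyphenyl}[(2R)-oxiran-2-yl]methanol (erythro, 7S,8R)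
Conditions: Ti(OiPr)4 (cat.), L-(+)-DIPT (cat.), TBHP (0.45 equiv), 4 Å MS, CH2Cl2, −20 °C
Reagents that add atoms: tert-butyl hydroperoxide, CC(C)(C)OO
Why: Sharpless kinetic resolution: with L-(+)-DIPT the R enantiomer of 4 is the matched one and should be epoxidised to the erythro epoxy alcohol, while (S)-4 reacts much more slowly and stays behind because less than half an equivalent of oxidant is offered. This fixes C7, which is kept to the end, and C8, which is erased in step 6. The label at C7 changes from R to S only because the oxirane carbon outranks the aryl group.

Step 4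
Reactants: 6 (E)-3-(3,4,5-trimethoxyphenyl)prop-2-en-1-ol
Product: 7 5-[(E)-3-bromoprop-1-en-1-yl]-1,2,3-trimethoxybenzene
Conditions: PBr3, Et2O, 0 °C; used crude
Reagents that add atoms: phosphorus tribromide, BrP(Br)Br
Why: Bromination of a primary allylic alcohol through its phosphite ester (SN2) keeps the E-alkene and the conjugated primary position. The electron-rich cinnamyl bromide ionises easily and is therefore carried on at once.

Step 5
Reactants: 5 (S)-{4-[(tert-butyldimethylsilyl)oxy]-3,5-dimethoxyphenyl}[(2R)-oxiran-2-yl]methanol; 7 5-[(E)-3-bromoprop-1-en-1-yl]-1,2,3-trimethoxybenzene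
Product: 8 (2R)-2-[(S)-{4-[(tert-butyldimethylsilyl)oxy]-3,5-dimethoxyphenyl}{[(2E)-3-(3,4,5-trimethoxyphenyl)prop-2-en-1-yl]oxy}methyl]oxirane
Conditions: NaH, nBu4NI (cat.), THF/DMF, 0 °C
Reagents that add atoms: none
Why: Williamson ether synthesis (SN2 at C9' of a reactive allylic bromide) forms O7–C9' and touches no bond at C7 or C8. The aprotic medium and the low temperature should hold back Payne migration of the alkoxide, as in O-benzylations of related 1,2-epoxy-3-ols.

Step 6
Reactants: 8 (2R)-2-[(S)-{4-[(tert-butyldimethylsilyl)oxy]-3,5-dimethoxyphenyl}{[(2E)-3-(3,4,5-trimethoxyphenyl)prop-2-en-1-yl]oxy}methyl]oxirane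
Product: 11 tert-butyl{2,6-dimethoxy-4-[(1R,3aS,4R,6aS)-4-(3,4,5-trimethoxyphenyl)tetrahydro-1H,3H-furo[3,4-c]furan-1-yl]phenoxy}dimethylsilane, via bis-titanated tetrahydrofuran 9 (not isolated), via benzylic iodide 10 (not isolated)
Conditions: Cp2TiCl2 (2.5 equiv), Zn dust, THF, rt, decanted and added slowly to 8 in THF, rt; then I2 (1.3 equiv), THF, rt to 50 °C; aq. NaH2PO4/Na2S2O3
Reagents that add atoms: none
Why: The step is a titanocene(III)-mediated reductive epoxide opening and radical cyclisation with iodine-induced ionic ring closure, a reaction type known for epoxy allyl and epoxy cinnamyl ethers. Cp2TiCl binds the oxirane oxygen and transfers one electron, so that the C8–O bond breaks to the secondary β-titanoxy radical at C8 and not the C9–O bond to a primary one; C8 becomes planar, hence its configuration in 8 does not matter. Ring A (O7–C7–C8–C8'–C9') closes by 5-exo-trig attack of C8 on C8' of the E-styrene, favoured over 6-endo by orbital overlap and by the benzylic C7' radical that results. In the chair-like 5-hexenyl transition state the aryl group on C7 lies pseudo-equatorial, the CH2OTi branch on C8 turns away from it (C8 trans to the aryl group) and follows the 1,5-cis preference of radicals substituted at the attacking carbon (C9 cis to C7'), so the single fixed centre C7 controls C8 and C8'. A second Cp2TiCl traps the C7' radical as 9, iodine turns it into the labile benzylic iodide 10, and the C9–O–Ti alkoxide displaces iodide (5-exo-tet, SN1-like at the trimethoxybenzylic carbon) to close ring B (O9–C9–C8–C8'–C7'). Because only an isomer with C9 and C7' cis on ring A can reach the cis-fused bicycle, a minor trans isomer stays monocyclic and is removed. The C–O bond forms on the rotamer that keeps the aryl group on the convex face, trans to C9', which sets C7' as R whatever the configuration of 9 or 10. The step needs cyclisation to be faster than deoxygenation of the β-titanoxy radical by a second Ti(III), which is secured by slow addition to dilute 8 and by the fast addition to a styrene, and it needs no ionisation at C7, which is secured by the non-acidic medium.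

Step 7
Reactants: 11 tert-butyl{2,6-dimethoxy-4-[(1R,3aS,4R,6aS)-4-(3,4,5-trimethoxyphenyl)tetrahydro-1H,3H-furo[3,4-c]furan-1-yl]phenoxy}dimethylsilane
Product: 12 2,6-dimethoxy-4-[(1R,3aS,4R,6aS)-4-(3,4,5-trimethoxyphenyl)tetrahydro-1H,3H-furo[3,4-c]furan-1-yl]phenol (target)
Conditions: TBAF, AcOH, THF, 0 °C
Reagents that add atoms: none
Why: Fluoride-induced cleavage of an aryl silyl ether. Acetic acid buffers the phenoxide, so neither oxidation of the syringyl ring under base nor ionisation at C7 or C7' under acid should occur, and no stereocentre is touched.

## Compound list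

1 | syringaldehyde | COc1cc(C=O)cc(OC)c1O | starting material
2 | 4-[(tert-butyldimethylsilyl)oxy]-3,5-dimethoxybenzaldehyde | COc1cc(C=O)cc(OC)c1O[Si](C)(C)C(C)(C)C | intermediate
3 | vinylmagnesium bromide | C=C[Mg]Br | starting material
4 | rac-1-{4-[(tert-butyldimethylsilyl)oxy]-3,5-dimethoxyphenyl}prop-2-en-1-ol | COc1cc(C(O)C=C)cc(OC)c1O[Si](C)(C)C(C)(C)C | intermediate
5 | (S)-{4-[(tert-butyldimethylsilyl)oxy]-3,5-dimethoxyphenyl}[(2R)-oxiran-2-yl]methanol | COc1cc([C@H](O)[C@H]2CO2)cc(OC)c1O[Si](C)(C)C(C)(C)C | intermediate
6 | (E)-3-(3,4,5-trimethoxyphenyl)prop-2-en-1-ol | COc1cc(/C=C/CO)cc(OC)c1OC | starting material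
7 | 5-[(E)-3-bromoprop-1-en-1-yl]-1,2,3-trimethoxybenzene | COc1cc(/C=C/CBr)cc(OC)c1OC | intermediate
8 | (2R)-2-[(S)-{4-[(tert-butyldimethylsilyl)oxy]-3,5-dimethoxyphenyl}{[(2E)-3-(3,4,5-trimethoxyphenyl)prop-2-en-1-yl]oxy}methyl]oxirane | COc1cc([C@H](OC/C=C/c2cc(OC)c(OC)c(OC)c2)[C@H]3CO3)cc(OC)c1O[Si](C)(C)C(C)(C)C | intermediate
9 | (2R,3S,4S)-tetrahydrofuran with C9–O–TiClCp2 and C7'–TiClCp2, C7' not defined (Cp drawn σ-bound) | COc1cc([C@@H]2OC[C@@H](C(c3cc(OC)c(OC)c(OC)c3)[Ti](Cl)(C3C=CC=C3)C3C=CC=C3)[C@H]2CO[Ti](Cl)(C3C=CC=C3)C3C=CC=C3)cc(OC)c1O[Si](C)(C)C(C)(C)C | intermediate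
10 | (2R,3S,4S)-tetrahydrofuran with C9–O–TiClCp2 and benzylic C7'–I, C7' not defined (Cp drawn σ-bound) | COc1cc([C@@H]2OC[C@@H](C(I)c3cc(OC)c(OC)c(OC)c3)[C@H]2CO[Ti](Cl)(C3C=CC=C3)C3C=CC=C3)cc(OC)c1O[Si](C)(C)C(C)(C)C | intermediate
11 | tert-butyl{2,6-dimethoxy-4-[(1R,3aS,4R,6aS)-4-(3,4,5-trimethoxyphenyl)tetrahydro-1H,3H-furo[3,4-c]furan-1-yl]phenoxy}dimethylsilane | COc1cc([C@@H]2OC[C@@H]3[C@H]2CO[C@H]3c2cc(OC)c(OC)c(OC)c2)cc(OC)c1O[Si](C)(C)C(C)(C)C | intermediate
12 | 2,6-dimethoxy-4-[(1R,3aS,4R,6aS)-4-(3,4,5-trimethoxyphenyl)tetrahydro-1H,3H-furo[3,4-c]furan-1-yl]phenol | COc1cc([C@@H]2OC[C@@H]3[C@H]2CO[C@H]3c2cc(OC)c(OC)c(OC)c2)cc(OC)c1O | target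

## Step count and least certain steps

Total step count: 7. Longest linear sequence: 6 (steps 1, 2, 3, 5, 6, 7).

**Step 6 (key step).**
- **Risk at the start of the sequence:** the β-titanoxy radical may be trapped by a second Ti(III) and lose Ti–O, which deoxygenates the epoxide before it cyclises.
- **Risk at the end of the sequence:** the benzylic titanium species may be protonated, or the benzylic iodide may lose HI, so the oxidative closure of ring B is missed. Any HI that builds up could also erode the exo selectivity at C7'.
- **Fallback (sets out from 5, returns at 11):** it needs no oxidative termination.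
  - Sonogashira coupling of commercial 5-iodo-1,2,3-trimethoxybenzene with propargyl alcohol gives 3-(3,4,5-trimethoxyphenyl)prop-2-yn-1-ol F1.
  - PBr3 converts this into the propargylic bromide F2, and Williamson etherification of 5 gives the epoxy propargyl ether F3.
  - Titanocene(III) (catalytic Cp2TiCl2, Mn, collidine hydrochloride, THF) opens the epoxide as before, the C8 radical closes ring A by 5-exo-dig attack on the alkyne, and the vinyl radical simply takes up hydrogen. The product is the 4-benzylidene tetrahydrofuran alcohol F4.
  - Ring B is then closed in a separate polar step, an acid-catalysed intramolecular hydroalkoxylation of the electron-rich styrene (catalytic camphorsulfonic acid, CH2Cl2, low temperature). Protonation at C8' gives the C7' cation. Only the C8' epimer with C7' cis to C9 can be captured by O9, while the other returns to F4 by loss of the proton, and 11 results.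

**Step 3.**
- **Risk:** a terminal vinyl group is the least nucleophilic alkene class for the titanium tartrate catalyst, so the epoxidation may be slow. The Lewis acid may then have time to ionise the electron-rich benzylic allylic alcohol (1,3-transposition, loss of enantiomeric purity) or to open the product epoxide with isopropoxide.
- **Fallback (sets out from 4, returns at 5):** it separates resolution from oxidation.
  - Lipase-catalysed acylation (Candida antarctica lipase B, vinyl acetate, toluene) should acylate the R alcohol, in line with the usual large/medium rule for secondary alcohols, to give the (R)-acetate F5.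
  - DIBAL-H at −78 °C frees the (R)-allylic alcohol F6.
  - Hydroxyl-directed epoxidation (VO(acac)2, TBHP, CH2Cl2), which favours the erythro isomer for such alcohols, gives 5. Any shortfall in facial selectivity at C8 is harmless because C8 is erased in step 6.

**Step 5.**
- **Risk:** Payne migration or intermolecular opening of the oxirane by the alkoxide, ionisation or SN2' reaction of the labile bromide 7, and attack of the base on the aryl silyl ether.
- **Fallback (sets out from 6 together with 5, returns at 8):** it replaces the SN2 reaction by a π-allyl metal reaction and bypasses 7.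
  - Methyl chloroformate and pyridine convert 6 into the allylic methyl carbonate F7.
  - A Tsuji–Trost O-allylation of the zinc alkoxide of 5 (Et2Zn 0.5 equiv, Pd(0), phosphine, THF, rt) should attack the unsubstituted terminus C9' of the aryl-substituted π-allyl complex, which keeps the styrene conjugation and gives 8 under almost neutral conditions.

## Further compounds

F1 | step 6 | 3-(3,4,5-trimethoxyphenyl)prop-2-yn-1-ol | COc1cc(C#CCO)cc(OC)c1OC
F2 | step 6 | 5-(3-bromoprop-1-yn-1-yl)-1,2,3-trimethoxybenzene | COc1cc(C#CCBr)cc(OC)c1OC
F3 | step 6 | (2R)-2-[(S)-{4-[(tert-butyldimethylsilyl)oxy]-3,5-dimethoxyphenyl}{[3-(3,4,5-trimethoxyphenyl)prop-2-yn-1-yl]oxy}methyl]oxirane | COc1cc([C@H](OCC#Cc2cc(OC)c(OC)c(OC)c2)[C@H]3CO3)cc(OC)c1O[Si](C)(C)C(C)(C)C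
F4 | step 6 | [(2R,3S)-2-{4-[(tert-butyldimethylsilyl)oxy]-3,5-dimethoxyphenyl}-4-(3,4,5-trimethoxybenzylidene)oxolan-3-yl]methanol (alkene geometry not defined) | COc1cc([C@@H]2OCC(=Cc3cc(OC)c(OC)c(OC)c3)[C@H]2CO)cc(OC)c1O[Si](C)(C)C(C)(C)C
F5 | step 3 | (R)-1-{4-[(tert-butyldimethylsilyl)oxy]-3,5-dimethoxyphenyl}prop-2-en-1-yl acetate | COc1cc([C@H](OC(C)=O)C=C)cc(OC)c1O[Si](C)(C)C(C)(C)C
F6 | step 3 | (R)-1-{4-[(tert-butyldimethylsilyl)oxy]-3,5-dimethoxyphenyl}prop-2-en-1-ol | COc1cc([C@H](O)C=C)cc(OC)c1O[Si](C)(C)C(C)(C)C
F7 | step 5 | methyl (E)-3-(3,4,5-trimethoxyphenyl)prop-2-en-1-yl carbonate | COC(=O)OC/C=C/c1cc(OC)c(OC)c(OC)c1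
A1 | alternative 1 | sinapyl alcohol | COc1cc(/C=C/CO)cc(OC)c1O
A2 | alternative 1 | rac-syringaresinol (one enantiomer drawn) | COc1cc([C@@H]2OC[C@@H]3[C@H]2CO[C@H]3c2cc(OC)c(O)c(OC)c2)cc(OC)c1O
A3 | alternative 2 | [(1S,2S,3R,4R)-3-(4-hydroxy-3,5-dimethoxyphenyl)-4-(3,4,5-trimethoxyphenyl)cyclobutane-1,2-diyl]dimethanol | OC[C@@H]1[C@@H](CO)[C@H](c2cc(OC)c(OC)c(OC)c2)[C@H]1c3cc(OC)c(O)c(OC)c3
A4 | alternative 3 | 2,6-dimethoxy-4-{(4R,5S)-5-[(E)-2-(3,4,5-trimethoxyphenyl)ethenyl]-1,3-dioxan-4-yl}phenyl pivalate | COc1cc([C@@H]2OCOC[C@@H]2/C=C/c3cc(OC)c(OC)c(OC)c3)cc(OC)c1OC(=O)C(C)(C)C
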